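The runs were computed with constants of no real substance, and the scatter is random.

Percent of the charge per hour is the unit in which a feed and a reaction can be set against each other. These are the flasks, the readings and the questions:

| flask | starting material | protic impurity | capture agent | remark | time |
|---|---|---|---|---|---|
| dusk | 11 mM | 2.2 mM | 0.22 mM | run made earlier |  |
| summer | 11 mM | 2.2 mM | 0.31 mM | run made earlier |  |
| spring | 11 mM | 2.2 mM | 0.48 mM | run made earlier |  |
| autumn | 16 mM | 2.2 mM | 0.22 mM | run made earlier |  |
| Monday's | 11 mM | 2.20 mM | 0.220 mM | everything together in a closed stirred flask, run for 3.0 d | 3.0 d |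
| Saturday's | 11 mM (fed, over 3.00 d) | 2.20 mM | 0.220 mM | all but starting material at the start; starting material goes in evenly over 3.00 d, the run ends at 3.0 d | 3.0 d |
| Tuesday's | 11 mM | 2.20 mM | 0.220 mM | one stirred flow tank at steady state, fed with the mixture as stated, mean residence time 3.0 d |  |

- dusk (time / h: target / %, starting material / %): 8.00: 92.3, 0.5; 15.0: 91.3, 0; 25.0: 91.0, 0; 30.0: 91.3, 0.8; 40.0: 91.6, 0
- summer (time / h: target / %, starting material / %): 4.00: 88.6, 2.9; 10.0: 92.3, 0; 20.0: 91.5, 0.4; 30.0: 90.9, 0; 40.0: 91.4, 0
- spring (time / h: target / %, starting material / %): 3.00: 81.9, 7.4; 6.00: 91.1, 0.7; 12.0: 92.0, 0.1; 25.0: 93.3, 0; 40.0: 92.0, 0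
- autumn (time / h: target / %, starting material / %): 8.00: 90.5, 0.6; 15.0: 91.5, 0; 25.0: 91.8, 0.1; 30.0: 92.0, 0; 40.0: 91.6, 0.2

(scatter of a reading: 0.5 percentage points)

- the stated concentrations are those of everything mixed, before any reaction; amounts are the same in each set-up
- the analysis behind the earlier runs scatters by 0.5 percentage points, standard deviation
- the feed brings no volume worth counting
- the earlier runs were made in a closed, stirred flask

1. the set-up with the highest amount of target at the outlet or at the end, in percent of the starting material put in ("none" if the first two lie within 2 percentage points) (Monday's / Saturday's / Tuesday's / none)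
2. amount of target at the outlet or at the end, in percent of the starting material put in, Monday's
3. amount of target at the outlet or at the end, in percent of the starting material put in, Saturday's
4. amount of target at the outlet or at the end, in percent of the starting material put in, Tuesday's

In the dusk run, which has Monday's recipe, the target stays flat at a mean of 91.5 %, so I expect that for Monday's closed flask. The question is what a steady feed costs. I take the starting material's fall as first order. Its rate constant k, read from the spring run, where 7.4 % is left after 3.00 h, is:

k = ln(charge / amount left) / time = 0.868 h⁻¹

In a fed flask the amount of starting material climbs until the reaction removes it as fast as the feed brings it. Setting those two rates equal and dividing makes time drop out: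

amount standing = feed rate / k = 1 / (k × dosing time) = 1.60 %

I call this the hold-up: the steady-state share of the charge that stands unreacted while the feed runs. The mean life 1.15 h is far shorter than the 3.00 d of dosing, so Saturday's flask should be at its hold-up by the end. Tuesday's tank, with its residence time 3.0 d, lets out 1/(1 + k × residence time) = 1.57 %, practically the same share.

My reckoning is therefore 89.9 % for Saturday's and Tuesday's. The gap to Monday's is smaller than the margin of 2 percentage points, so I commit to none.

The forecast gives 91.6 % for Monday's, 89.4 % for Saturday's and 89.4 % for Tuesday's, and it chooses Monday's: “The gap of about 2.2 points is marginal, but it favours Monday's”.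

The simulation gives 91.8 % for Monday's, 90.8 % for Saturday's and 91.8 % for Tuesday's, so the choice is none. My Tuesday's figure stands 1.9 points lower than the result.

    open intermediate → target (k = 2.13 h⁻¹)
    open intermediate + capture agent → trapped intermediate (k = 9.11 M⁻¹ h⁻¹)
    starting material + open intermediate → side product (k = 3.42 M⁻¹ h⁻¹)
    starting material ⇌ open intermediate (K = 2.00, k = 1.10 h⁻¹)
    starting material + protic impurity → quenched substrate (k = 37.2 M⁻¹ h⁻¹)

Saturday's flask ends with 1.50 % of starting material, close to the hold-up of 1.60 %, and at 1.53 d the forward step to open intermediate uses starting material 17 times as fast as the step with protic impurity. A neighbour flask, like Saturday's but with 0.55 mM of protic impurity, holds 1.56 % of starting material at its end, again close to the hold-up, while its target stands at 95.8 %.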